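The ten-membered carbocycle is cut at C1–C2, the only ring bond whose two carbons are plain CH2 groups, lying between the methyl-bearing C10 and the C3 ketone. One ring-closing metathesis joins a C10 vinyl group to a C3 vinyl ketone and closes the ring as an enone that is later hydrogenated. The precursor is an open-chain diene already folded by the cis-fused C6/C7 γ-lactone and a C4/C5 acetonide, with the lactone methylene masked as a C13 benzyloxymethyl group. It is built from an L-erythrulose ketone (C6–C9) and a 2-methylglycidol-derived aldehyde (C3–C5) by boron aldol, butenolide formation, cis-hydrogenation and anti-crotylation.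

Key step: step 22

Remark: locants are those of the target skeleton (ring C1–C10 with C3 ketone, C4 methyl carbinol, C5 and C9 acyloxy, C6 lactone oxygen, C7 ring fusion, C8 hydroxyl, C10 methyl; C11–C13 lactone α-carbon, carbonyl and methylene); starting materials 1, 5, 12, 16, 23, 26, 31 and 39 are assumed commercial; O13 is carried as a benzyl ether so that it differs from silylated O8 and is cleaved in the hydrogenation of C1=C2; alcohol 32 is used as its C3 epimer mixture because step 21 removes that centre.

Step 1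
Reactants: 1 (R)-2-methylglycidol
Product: 2 (R)-3-(4-methoxybenzyloxy)-2-methylpropane-1,2-diol
Conditions: 4-MeOC6H4CH2OH (3 equiv), NaH (0.2 equiv), DMF, 60 °C
Reagents that add atoms: 4-methoxybenzyl alcohol, COc1ccc(CO)cc1
Why: Base-catalysed SN2 alcoholysis of the 2,2-disubstituted epoxide at its unsubstituted CH2 leaves the quaternary C4–O bond untouched, so C4 keeps the configuration of the glycidol.

Step 2
Reactants: 2 (R)-3-(4-methoxybenzyloxy)-2-methylpropane-1,2-diol
Product: 3 (S)-2-hydroxy-3-(4-methoxybenzyloxy)-2-methylpropanal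
Conditions: SO3·pyridine, DMSO, iPr2NEt, CH2Cl2, 0 °C
Reagents that add atoms: none
Why: Parikh–Doering oxidation converts the primary alcohol into the aldehyde without glycol cleavage, the tertiary C4 alcohol being inert and the α-carbon having no hydrogen to epimerise.

Step 3
Reactants: 3 (S)-2-hydroxy-3-(4-methoxybenzyloxy)-2-methylpropanal
Product: 4 (S)-3-(4-methoxybenzyloxy)-2-methyl-2-(trimethylsilyloxy)propanal (C3–C5 aldehyde)
Conditions: TMSCl, imidazole, DMF, 0 °C
Reagents that add atoms: chlorotrimethylsilane, C[Si](C)(C)Cl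
Why: Silyl ether formation masks the tertiary hydroxyl from the boron reagent of step 6 with a group that mild acid removes in step 7.

Step 4
Reactants: 5 L-erythrulose
Product: 6 3,4-O-isopropylidene-L-erythrulose
Conditions: Me2C(OMe)2, CSA (cat.), acetone, rt
Reagents that add atoms: 2,2-dimethoxypropane, COC(C)(C)OC
Why: Acid-catalysed transketalisation closes the five-membered dioxolane on the vicinal diol (later O8/O9) and leaves the primary hydroxyl (later O6) free, C8 being the native stereocentre of the ketose.

Step 5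
Reactants: 6 3,4-O-isopropylidene-L-erythrulose
Product: 7 1-O-TBS-3,4-O-isopropylidene-L-erythrulose (C6–C9 ketone)
Conditions: TBSCl, imidazole, DMF, 0 °C
Reagents that add atoms: tert-butyldimethylsilyl chloride, CC(C)(C)[Si](C)(C)Cl
Why: Standard silylation of the primary hydroxyl gives the α-silyloxy ketone needed for regioselective and Z-selective boron enolisation.

Step 6
Reactants: 7 1-O-TBS-3,4-O-isopropylidene-L-erythrulose; 4 (S)-3-(4-methoxybenzyloxy)-2-methyl-2-(trimethylsilyloxy)propanal
Product: 9 C3–C9 syn-aldol adduct (5-OH 6-OTBS 7-ketone), via dicyclohexylboron Z-enolate 8 (not isolated)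
Conditions: Chx2BCl, Et3N, Et2O, −78 to 0 °C; then 4, −78 to 0 °C; H2O2, pH 7 buffer, MeOH
Reagents that add atoms: none
Why: In this erythrulose-type boron aldol the silyloxymethyl side is enolised to the Z(O)-enolate, which adds through a Zimmerman–Traxler chair (O5 syn to O6) on the enolate face opposite the dioxolane CH2 with the C8–O bond opposed to the enolate C–O bond, so C5 and C6 should be set syn to O8 as the target requires while the weakly biased α-quaternary aldehyde follows the reagent.

Step 7
Reactants: 9 C3–C9 syn-aldol adduct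
Product: 10 4,5:8,9-di-O-isopropylidene 6-O-TBS 7-ketone
Conditions: Me2C(OMe)2, PPTS (cat.), acetone, rt
Reagents that add atoms: 2,2-dimethoxypropane, COC(C)(C)OC
Why: Acid-catalysed transketalisation strips the labile tertiary TMS ether and ties O4 and O5 into the dioxolane, the only vicinal diol available while O6 stays silylated.

Step 8
Reactants: 10 4,5:8,9-di-O-isopropylidene 6-O-TBS 7-ketone
Product: 11 6-hydroxy 7-ketone (α-ketol)
Conditions: HF·pyridine, pyridine, THF, 0 °C to rt
Reagents that add atoms: none
Why: Fluoride cleavage of the secondary TBS ether under buffered non-basic conditions frees O6 without enolising the ketone, so C6 and C8 should not epimerise.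

Step 9
Reactants: 11 6-hydroxy 7-ketone; 12 (triphenylphosphoranylidene)ketene
Product: 14 C7=C11 butenolide (6,12-olide), via O6 phosphoranylideneacetate 13 (not isolated)
Conditions: toluene, 90 °C
Reagents that add atoms: none
Why: In this Bestmann butenolide synthesis the C6 hydroxyl adds to the ketene ylide and the ester-stabilised phosphorane closes onto the C7 ketone by intramolecular Wittig olefination, forming the lactone with the C6–O bond and its configuration intact.

Step 10
Reactants: 14 C7=C11 butenolide
Product: 15 cis-fused saturated lactone (H6/H7 cis)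
Conditions: H2 (1 atm), Pd/C (palladium on carbon), pyridine (0.5 equiv), EtOAc, rt
Reagents that add atoms: none
Why: Heterogeneous hydrogenation delivers hydrogen to the butenolide face opposite the bulky dioxolanyl group on C6, which should make H6 and H7 cis and set C7 as the cis-β,γ-disubstituted lactone, while pyridine suppresses hydrogenolysis of the PMB ether.

Step 11
Reactants: 15 cis-fused saturated lactone; 16 benzyl chloromethyl ether
Product: 18 11-(benzyloxymethyl) lactone (C13 trans to C8), via lithium lactone enolate 17 (not isolated)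
Conditions: LDA, THF, −78 °C; then 16, DMPU, −78 to −30 °C
Reagents that add atoms: none
Why: Kinetic lactone enolate alkylation with the reactive chloromethyl ether occurs anti to the C7 side chain and gives the trans C11 benzyloxymethyl lactone, a centre that is erased when the methylene is unveiled.

Step 12
Reactants: 18 11-(benzyloxymethyl) lactone
Product: 19 8,9-diol
Conditions: AcOH–H2O (4:1), rt
Reagents that add atoms: none
Why: In this chemoselective acetal hydrolysis the terminal monosubstituted dioxolane is cleaved much faster than the fully substituted C4/C5 dioxolane, and mild acid at room temperature should leave the lactone on O6.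

Step 13
Reactants: 19 8,9-diol
Product: 20 8,9-bis-O-TBS ether
Conditions: TBSOTf, 2,6-lutidine, CH2Cl2, −78 to 0 °C
Reagents that add atoms: tert-butyldimethylsilyl trifluoromethanesulfonate, CC(C)(C)[Si](C)(C)OS(=O)(=O)C(F)(F)F
Why: Silyl triflate silylation protects both hydroxyls at once and places on O8 the TBS group that stays until the last step.

Step 14
Reactants: 20 8,9-bis-O-TBS ether
Product: 21 8-O-TBS 9-ol
Conditions: HF·pyridine, pyridine, THF, 0 °C
Reagents that add atoms: none
Why: In this selective desilylation the unhindered primary TBS ether is cleaved by buffered HF·pyridine well before the hindered secondary ether on O8.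

Step 15
Reactants: 21 8-O-TBS 9-ol
Product: 22 8-O-TBS C9 aldehyde
Conditions: DMP, pyridine, CH2Cl2, 0 °C to rt
Reagents that add atoms: none
Why: Dess–Martin oxidation under buffered non-basic conditions gives the α-silyloxy aldehyde without epimerising C8.

Step 16
Reactants: 22 8-O-TBS C9 aldehyde; 23 (E)-but-2-ene
Product: 25 homoallylic alcohol (9-OH 10-Me anti with O9 syn to O8), via (E)-crotyldiisopinocampheylborane 24 (not isolated)
Conditions: 23, KOtBu, n-BuLi, THF, −45 °C; (+)-Ipc2BOMe, −78 °C; BF3·OEt2; then 22, −78 °C; NaBO3·4H2O, THF–H2O, rt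
Reagents that add atoms: none
Why: In this Brown crotylboration the E-crotylborane reacts through a closed chair transition state to give the anti C9-OH/C10-Me pair, and the isopinocampheyl groups derived from (−)-α-pinene direct attack to the Re face of the aldehyde, which should override the Felkin preference of the α-silyloxy aldehyde and place O9 syn to O8.

Step 17
Reactants: 25 homoallylic alcohol; 26 (R)-2-methylbutanoic acid
Product: 28 C9 (R)-2-methylbutanoate, via mixed trichlorobenzoic anhydride 27 (not isolated)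
Conditions: 26, 2,4,6-Cl3C6H2COCl, Et3N, THF, rt; then 25, DMAP, toluene, rt
Reagents that add atoms: none
Why: Yamaguchi esterification acylates the hindered C9 alcohol through the mixed anhydride under mild base, conditions under which the α-stereocentre of the acid should not racemise.

Step 18
Reactants: 28 C9 (R)-2-methylbutanoate
Product: 29 C3 primary alcohol
Conditions: DDQ, CH2Cl2–pH 7 buffer, 0 °C
Reagents that add atoms: none
Why: Oxidative cleavage of the electron-rich PMB ether by DDQ frees the C3 hydroxyl and leaves the benzyl ether, silyl ether, acetonide and terminal alkene untouched.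

Step 19
Reactants: 29 C3 primary alcohol
Product: 30 C3 aldehyde
Conditions: DMP, pyridine, CH2Cl2, 0 °C to rt
Reagents that add atoms: none
Why: Dess–Martin oxidation gives the aldehyde, which cannot epimerise because C4 is quaternary.

Step 20
Reactants: 30 C3 aldehyde; 31 vinylmagnesium bromide
Product: 32 C3 allylic alcohol (both C3 epimers)
Conditions: THF, −78 °C; NH4Cl aq.
Reagents that add atoms: none
Why: Grignard addition at −78 °C is far faster at the aldehyde than at the lactone or the hindered ester, and the new C3 carbinol centre is irrelevant because it is oxidised next.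

Step 21
Reactants: 32 C3 allylic alcohol
Product: 33 diene with C3 vinyl ketone and C10 vinyl group (metathesis precursor)
Conditions: DMP, pyridine, CH2Cl2, 0 °C
Reagents that add atoms: none
Why: Dess–Martin oxidation of the allylic alcohol gives the vinyl ketone under neutral conditions that avoid conjugate addition to the enone.

Step 22
Reactants: 33 diene with C3 vinyl ketone and C10 vinyl group
Product: 34 ten-membered C1=C2 enone (Z expected)
Conditions: second-generation Grubbs catalyst (H2IMes)(PCy3)Cl2Ru=CHPh (10 mol%), CH2Cl2 (1 mM), 40 °C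
Reagents that add atoms: none
Why: The ruthenium benzylidene exchanges onto the more electron-rich C10 vinyl group, the resulting alkylidene adds across the C3 vinyl ketone in a [2+2] step to a ruthenacyclobutane, and cycloreversion releases the C1=C2 enone; loss of ethylene makes the closure irreversible. The closest known reaction type is enone-forming ring-closing metathesis to medium and large rings with NHC–ruthenium catalysts. The one ring formed is the ten-membered carbocycle C1–C10, closed by ring-closing metathesis of two terminal alkenes at the only unbranched, heteroatom-free ring bond. No stereocentre is created, and the geometry of C1=C2 does not matter because the alkene is hydrogenated in step 23. The selectivity needed is ring closure over intermolecular metathesis, which high dilution and the two five-membered rings already in the chain (the cis-fused C6/C7 lactone and the C4/C5 dioxolane, which turn the C3 and C10 ends toward each other) should secure. The lactone methylene is still a saturated benzyloxymethyl group, so no third alkene can engage C1 in a six-membered closure through C11.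

Step 23
Reactants: 34 ten-membered C1=C2 enone
Product: 35 saturated C3 ketone with free C13 hydroxymethyl
Conditions: H2 (1 atm), Pd(OH)2/C, EtOAc, rt
Reagents that add atoms: none
Why: Heterogeneous hydrogenation saturates the C1=C2 enone alkene and hydrogenolyses the benzyl ether in one operation, the ketone, esters, acetonide and silyl ether being inert.

Step 24
Reactants: 35 saturated C3 ketone with free C13 hydroxymethyl
Product: 37 α-methylene lactone (4,5-acetonide 8-O-TBS), via C13 mesylate 36 (not isolated)
Conditions: MsCl, Et3N, CH2Cl2, 0 °C; then DBU, rt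
Reagents that add atoms: none
Why: Sulfonylation of the only free hydroxyl followed by E1cB elimination through the lactone enolate gives the α-methylene lactone while O8 is still silylated, so no acyl migration from O9 can occur.

Step 25
Reactants: 37 α-methylene lactone (4,5-acetonide 8-O-TBS)
Product: 38 4,5-diol (8-O-TBS)
Conditions: Me2BBr, CH2Cl2, −78 °C; then NaHCO3 aq.
Reagents that add atoms: none
Why: Lewis acid cleavage of the isopropylidene ketal with Me2BBr at −78 °C is known to spare TBS ethers, esters and lactones, so the C4/C5 diol should be freed without touching O8.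

Step 26
Reactants: 38 4,5-diol (8-O-TBS); 39 angelic acid
Product: 41 5-O-angeloyl 8-O-TBS ether, via angelic trichlorobenzoic anhydride 40 (not isolated)
Conditions: 39, 2,4,6-Cl3C6H2COCl, Et3N, toluene, rt; then 38, toluene, 80 °C
Reagents that add atoms: none
Why: Yamaguchi-type acylation without DMAP transfers the angeloyl group to the secondary C5 hydroxyl (the tertiary C4 hydroxyl does not react) and avoids nucleophile-induced Z to E isomerisation to the tiglate.

Step 27
Reactants: 41 5-O-angeloyl 8-O-TBS ether
Product: 42 CNP0226386.1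
Conditions: HF·pyridine, pyridine, THF, 0 °C to rt
Reagents that add atoms: none
Why: Fluoride desilylation under mildly acidic HF·pyridine conditions frees O8 without base, so neither acyl migration from O9, translactonisation nor conjugate addition to the methylene lactone is expected.

Compound list

1 | (R)-2-methylglycidol, (R)-(2-methyloxiran-2-yl)methanol | OC[C@]1(C)CO1 | starting material
2 | (R)-3-(4-methoxybenzyloxy)-2-methylpropane-1,2-diol | COc1ccc(COC[C@](C)(O)CO)cc1 | intermediate
3 | (S)-2-hydroxy-3-(4-methoxybenzyloxy)-2-methylpropanal | COc1ccc(COC[C@](C)(O)C=O)cc1 | intermediate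
4 | (S)-3-(4-methoxybenzyloxy)-2-methyl-2-(trimethylsilyloxy)propanal (C3–C5 aldehyde) | COc1ccc(COC[C@](C)(O[Si](C)(C)C)C=O)cc1 | intermediate
5 | L-erythrulose, (S)-1,3,4-trihydroxybutan-2-one | OC[C@H](O)C(=O)CO | starting material
6 | 3,4-O-isopropylidene-L-erythrulose | OCC(=O)[C@@H]1COC(C)(C)O1 | intermediate
7 | 1-O-TBS-3,4-O-isopropylidene-L-erythrulose (C6–C9 ketone) | CC(C)(C)[Si](C)(C)OCC(=O)[C@@H]1COC(C)(C)O1 | intermediate
8 | dicyclohexylboron Z-enolate of 7 (not isolated) | CC(C)(C)[Si](C)(C)O/C=C(\OB(C1CCCCC1)C2CCCCC2)[C@@H]3COC(C)(C)O3 | intermediate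
9 | C3–C9 aldol adduct: 3-OPMB, 4-OTMS, 5-OH, 6-OTBS, 7-ketone, 8,9-acetonide; O4/O5 anti, O5/O6 syn, O6/O8 syn | COc1ccc(COC[C@](C)(O[Si](C)(C)C)[C@H](O)[C@@H](O[Si](C)(C)C(C)(C)C)C(=O)[C@@H]2COC(C)(C)O2)cc1 | intermediate
10 | 4,5:8,9-di-O-isopropylidene 6-O-TBS 7-ketone | COc1ccc(COC[C@]2(C)OC(C)(C)O[C@@H]2[C@@H](O[Si](C)(C)C(C)(C)C)C(=O)[C@@H]3COC(C)(C)O3)cc1 | intermediate
11 | 6-hydroxy 7-ketone (α-ketol), 4,5:8,9-bis-acetonide | COc1ccc(COC[C@]2(C)OC(C)(C)O[C@@H]2[C@@H](O)C(=O)[C@@H]3COC(C)(C)O3)cc1 | intermediate
12 | (triphenylphosphoranylidene)ketene (Bestmann ylide) | O=C=C=P(c1ccccc1)(c1ccccc1)c1ccccc1 | starting material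
13 | O6 (triphenylphosphoranylidene)acetate of 11 (not isolated) | COc1ccc(COC[C@]2(C)OC(C)(C)O[C@@H]2[C@@H](OC(=O)C=P(c4ccccc4)(c5ccccc5)c6ccccc6)C(=O)[C@@H]3COC(C)(C)O3)cc1 | intermediate
14 | C7=C11 butenolide (6,12-olide), 4,5:8,9-bis-acetonide, 3-OPMB | COc1ccc(COC[C@]2(C)OC(C)(C)O[C@@H]2[C@H]3OC(=O)C=C3[C@@H]4COC(C)(C)O4)cc1 | intermediate
15 | cis-fused saturated lactone (H6/H7 cis) | COc1ccc(COC[C@]2(C)OC(C)(C)O[C@@H]2[C@H]3OC(=O)C[C@H]3[C@@H]4COC(C)(C)O4)cc1 | intermediate
16 | benzyl chloromethyl ether | ClCOCc1ccccc1 | starting material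
17 | lithium enolate of lactone 15 (not isolated) | COc1ccc(COC[C@]2(C)OC(C)(C)O[C@@H]2[C@H]3OC(O[Li])=C[C@H]3[C@@H]4COC(C)(C)O4)cc1 | intermediate
18 | 11-(benzyloxymethyl) lactone, C13 trans to C8 on the lactone | COc1ccc(COC[C@]2(C)OC(C)(C)O[C@@H]2[C@H]3OC(=O)[C@H](COCc5ccccc5)[C@H]3[C@@H]4COC(C)(C)O4)cc1 | intermediate
19 | 8,9-diol | COc1ccc(COC[C@]2(C)OC(C)(C)O[C@@H]2[C@H]3OC(=O)[C@H](COCc4ccccc4)[C@H]3[C@@H](O)CO)cc1 | intermediate
20 | 8,9-bis-O-TBS ether | COc1ccc(COC[C@]2(C)OC(C)(C)O[C@@H]2[C@H]3OC(=O)[C@H](COCc4ccccc4)[C@H]3[C@@H](O[Si](C)(C)C(C)(C)C)CO[Si](C)(C)C(C)(C)C)cc1 | intermediate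
21 | 8-O-TBS 9-ol | COc1ccc(COC[C@]2(C)OC(C)(C)O[C@@H]2[C@H]3OC(=O)[C@H](COCc4ccccc4)[C@H]3[C@@H](O[Si](C)(C)C(C)(C)C)CO)cc1 | intermediate
22 | 8-O-TBS C9 aldehyde | COc1ccc(COC[C@]2(C)OC(C)(C)O[C@@H]2[C@H]3OC(=O)[C@H](COCc4ccccc4)[C@H]3[C@@H](O[Si](C)(C)C(C)(C)C)C=O)cc1 | intermediate
23 | (E)-but-2-ene | C/C=C/C | starting material
24 | (E)-crotyldiisopinocampheylborane from (−)-α-pinene (not isolated) | C/C=C/CB([C@H]1C[C@H]2C[C@@H]([C@@H]1C)C2(C)C)[C@H]3C[C@H]4C[C@@H]([C@@H]3C)C4(C)C | intermediate
25 | homoallylic alcohol: 9-OH and 10-Me anti, O9 syn to O8, C10 vinyl | COc1ccc(COC[C@]2(C)OC(C)(C)O[C@@H]2[C@H]3OC(=O)[C@H](COCc4ccccc4)[C@H]3[C@@H](O[Si](C)(C)C(C)(C)C)[C@H](O)[C@H](C)C=C)cc1 | intermediate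
26 | (R)-2-methylbutanoic acid | OC(=O)[C@H](C)CC | starting material
27 | (R)-2-methylbutanoic 2,4,6-trichlorobenzoic anhydride (not isolated) | O=C(OC(=O)[C@H](C)CC)c1c(Cl)cc(Cl)cc1Cl | intermediate
28 | C9 (R)-2-methylbutanoate | COc1ccc(COC[C@]2(C)OC(C)(C)O[C@@H]2[C@H]3OC(=O)[C@H](COCc4ccccc4)[C@H]3[C@@H](O[Si](C)(C)C(C)(C)C)[C@H](OC(=O)[C@H](C)CC)[C@H](C)C=C)cc1 | intermediate
29 | C3 primary alcohol | OC[C@]1(C)OC(C)(C)O[C@@H]1[C@H]2OC(=O)[C@H](COCc3ccccc3)[C@H]2[C@@H](O[Si](C)(C)C(C)(C)C)[C@H](OC(=O)[C@H](C)CC)[C@H](C)C=C | intermediate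
30 | C3 aldehyde | O=C[C@]1(C)OC(C)(C)O[C@@H]1[C@H]2OC(=O)[C@H](COCc3ccccc3)[C@H]2[C@@H](O[Si](C)(C)C(C)(C)C)[C@H](OC(=O)[C@H](C)CC)[C@H](C)C=C | intermediate
31 | vinylmagnesium bromide | C=C[Mg]Br | starting material
32 | C3 allylic alcohol (both C3 epimers) | C=CC(O)[C@]1(C)OC(C)(C)O[C@@H]1[C@H]2OC(=O)[C@H](COCc3ccccc3)[C@H]2[C@@H](O[Si](C)(C)C(C)(C)C)[C@H](OC(=O)[C@H](C)CC)[C@H](C)C=C | intermediate
33 | diene with C3 vinyl ketone and C10 vinyl group (metathesis precursor) | C=CC(=O)[C@]1(C)OC(C)(C)O[C@@H]1[C@H]2OC(=O)[C@H](COCc3ccccc3)[C@H]2[C@@H](O[Si](C)(C)C(C)(C)C)[C@H](OC(=O)[C@H](C)CC)[C@H](C)C=C | intermediate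
34 | ten-membered C1=C2 enone (metathesis product) | O=C1/C=C\[C@@H](C)[C@@H](OC(=O)[C@H](C)CC)[C@H](O[Si](C)(C)C(C)(C)C)[C@@H]3[C@@H](COCc4ccccc4)C(=O)O[C@@H]3[C@H]2OC(C)(C)O[C@@]12C | intermediate
35 | saturated C3 ketone with free C13 hydroxymethyl | O=C1CC[C@@H](C)[C@@H](OC(=O)[C@H](C)CC)[C@H](O[Si](C)(C)C(C)(C)C)[C@@H]3[C@@H](CO)C(=O)O[C@@H]3[C@H]2OC(C)(C)O[C@@]12C | intermediate
36 | C13 methanesulfonate of 35 (not isolated) | O=C1CC[C@@H](C)[C@@H](OC(=O)[C@H](C)CC)[C@H](O[Si](C)(C)C(C)(C)C)[C@@H]3[C@@H](COS(C)(=O)=O)C(=O)O[C@@H]3[C@H]2OC(C)(C)O[C@@]12C | intermediate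
37 | α-methylene lactone, 4,5-acetonide, 8-O-TBS | O=C1CC[C@@H](C)[C@@H](OC(=O)[C@H](C)CC)[C@H](O[Si](C)(C)C(C)(C)C)[C@@H]3C(=C)C(=O)O[C@@H]3[C@H]2OC(C)(C)O[C@@]12C | intermediate
38 | 4,5-diol, 8-O-TBS | O=C1CC[C@@H](C)[C@@H](OC(=O)[C@H](C)CC)[C@H](O[Si](C)(C)C(C)(C)C)[C@@H]3C(=C)C(=O)O[C@@H]3[C@@H](O)[C@@]1(C)O | intermediate
39 | angelic acid, (Z)-2-methylbut-2-enoic acid | OC(=O)/C(C)=C\C | starting material
40 | angelic 2,4,6-trichlorobenzoic anhydride (not isolated) | O=C(OC(=O)/C(C)=C\C)c1c(Cl)cc(Cl)cc1Cl | intermediate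
41 | 5-O-angeloyl 8-O-TBS ether | O=C1CC[C@@H](C)[C@@H](OC(=O)[C@H](C)CC)[C@H](O[Si](C)(C)C(C)(C)C)[C@@H]3C(=C)C(=O)O[C@@H]3[C@@H](OC(=O)/C(C)=C\C)[C@@]1(C)O | intermediate
42 | CNP0226386.1 | C=C1C(=O)O[C@H]2[C@@H]1[C@@H](O)[C@H](OC(=O)[C@H](C)CC)[C@H](C)CCC(=O)[C@](C)(O)[C@@H]2OC(=O)/C(C)=C\C | target

Total step count: 27. Longest linear sequence: 25 steps (steps 1–3 and 6–27).

Steps most likely to fail

Step 22 (ring-closing metathesis). Intermolecular metathesis may outrun cyclisation, or the electron-poor vinyl ketone may engage the ruthenium carbene too slowly for the strained ten-membered closure. The fallback sets out from allylic alcohol 32, whose C3 alkene is an ordinary allylic carbinol. Ring-closing metathesis of 32 with the same second-generation Grubbs catalyst at 1 mM should give the ten-membered cyclic allylic alcohol F1. Dess–Martin oxidation of F1 then returns to the route at enone 34.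

Step 16 (crotylboration). Reagent control may be too weak in this mismatched pairing, so that facial selectivity at C9 erodes toward the Felkin isomer, and the α-silyloxy aldehyde may epimerise at C8 during a slow addition. The fallback sets out from aldehyde 22. Addition of the allenylzinc reagent made from (S)-but-3-yn-2-yl methanesulfonate, Pd(OAc)2, PPh3 and Et2Zn in THF at −20 °C (Marshall propargylation, net inversion at the propargylic carbon, cyclic SE2′ transition state) should give the anti homopropargylic alcohol F2. Semihydrogenation of the terminal alkyne of F2 with H2 over Pd/CaCO3 poisoned with Pb(OAc)2 and quinoline returns to the route at homoallylic alcohol 25.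

Step 6 (boron aldol). Addition of the boron enolate to the hindered α-quaternary aldehyde may be sluggish, with loss of the TMS ether, retro-aldol on work-up or erosion of facial control. The fallback sets out from erythrulose acetonide 6 and bypasses steps 5–9. Heating 6 with ylide 12 in toluene should give the butenolide F3. TBSOTf and Et3N in CH2Cl2 at 0 °C convert F3 into the silyloxyfuran F4. A BF3·OEt2-promoted vinylogous Mukaiyama aldol of F4 with aldehyde 4 at −78 °C (threo-selective open transition state, Felkin addition to the α-silyloxy aldehyde) should give the hydroxy butenolide F5. Treatment of F5 with Me2C(OMe)2 and PPTS closes the C4/C5 acetonide and returns to the route at butenolide 14.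

Further compounds

F1 | step 22 | ten-membered cyclic C3 allylic alcohol with C1=C2 (both C3 epimers) | OC1/C=C\[C@@H](C)[C@@H](OC(=O)[C@H](C)CC)[C@H](O[Si](C)(C)C(C)(C)C)[C@@H]3[C@@H](COCc4ccccc4)C(=O)O[C@@H]3[C@H]2OC(C)(C)O[C@@]12C
F2 | step 16 | anti homopropargylic alcohol (9-OH, 10-Me, C10 ethynyl) | COc1ccc(COC[C@]2(C)OC(C)(C)O[C@@H]2[C@H]3OC(=O)[C@H](COCc4ccccc4)[C@H]3[C@@H](O[Si](C)(C)C(C)(C)C)[C@H](O)[C@H](C)C#C)cc1
F3 | step 6 | 4-[(4R)-2,2-dimethyl-1,3-dioxolan-4-yl]furan-2(5H)-one | O=C1OCC([C@@H]2COC(C)(C)O2)=C1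
F4 | step 6 | 2-(tert-butyldimethylsilyloxy)-4-[(4R)-2,2-dimethyl-1,3-dioxolan-4-yl]furan | CC(C)(C)[Si](C)(C)Oc1cc(co1)[C@@H]2COC(C)(C)O2
F5 | step 6 | vinylogous aldol adduct: 5-hydroxy 4-OTMS butenolide (6,12-olide, C7=C11) | COc1ccc(COC[C@](C)(O[Si](C)(C)C)[C@H](O)[C@H]2OC(=O)C=C2[C@@H]3COC(C)(C)O3)cc1
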